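Everything rests on cutting ring A from ring B at C1–C10 and C4–C5. Ring B carries its C7 oxygen 1,4 to the methyl-bearing quaternary C10, the pattern of (+)-dihydrocarvone when isopropenyl is read as a latent hydroxyl; C1–C4 plus one C4 methyl is ethyl vinyl ketone. The key step, an auxiliary-controlled Michael addition followed by aldol condensation, forms ring A, both bonds and the C10 stereocentre in one operation and gives (+)-α-cyperone. Its precursor is simply the (R)-1-phenylethylamine imine of commercial dihydrocarvone. C5, C9, C3, C2 and the side chain are then set by relay from C10 and C7 and by one auxiliary-controlled aldol.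

Key step: step 2

Remark: terpenoid numbering of the target is used for every bicyclic compound (ring A = C1–C5 and C10; ring B = C5–C10; C17 = methylene carbon on C8; C11–C12 = chain on C9; C13–C16 = succinimide carbons); β is the face of the C10 methyl, α the opposite face.
Remark: commercial (+)-dihydrocarvone contains some of its C2 epimer; both epimers give the same enamine, so the mixture is used as received.
Remark: (+)-α-cyperone already has C10 and the C7 substituent in the configuration of the target, so neither centre is inverted later.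
Remark: the hydroxymethyl ketone of step 10 is drawn as its equatorial 8α epimer; this centre is removed in step 11.

Step 1
Reactants: 1 (+)-dihydrocarvone; 2 (R)-1-phenylethylamine
Product: 3 (E)-N-[(R)-1-phenylethyl]imine of dihydrocarvone
Conditions: TsOH·H2O (cat.), toluene, reflux, Dean–Stark
Reagents that add atoms: none
Why: Acid-catalysed imine formation with azeotropic removal of water should go to completion, and the C2 epimers of 1 converge because C2 becomes trigonal in the reactive enamine tautomer while C5 is untouched.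

Step 2
Reactants: 3 imine of dihydrocarvone; 4 ethyl vinyl ketone
Product: 7 (+)-α-cyperone, via Michael adduct imine 5 (not isolated), via diketone 6 (not isolated)
Conditions: 4 (1.3 equiv), THF, 40 °C, 4 d; then 10% aq AcOH, rt; then NaOMe, MeOH, rt
Reagents that add atoms: none
Why: Imine 3 equilibrates with its more substituted secondary enamine tautomer, which adds to 4 through a compact chair-like aza-ene transition state in which the N–H hydrogen is delivered to the α-carbon of the enone while the C1–C10 bond forms, giving imine 5; aqueous acetic acid then releases diketone 6 and the auxiliary, and methoxide closes ring A by aldol addition of the C4 enolate to the C5 ketone followed by E1cB dehydration. The closest known reaction type is the deracemising Michael alkylation of 1-phenylethylamine imines of 2-methylcyclohexanones with vinyl ketones, completed as a Robinson annulation. Ring A closes in a 6-(enolendo)-exo-trig aldol. The new quaternary centre C10 is controlled by the auxiliary: the enone approaches the enamine face opposite the phenyl group, which for the (R)-amine is the face trans to the isopropenyl group, so the methyl ends up cis to it. The step needs alkylation at the methyl-bearing carbon, secured because only the more substituted enamine tautomer has the syn N–H required for the concerted hydrogen transfer, and it needs reagent control to outweigh the ring's own preference for axial attack cis to the isopropenyl group, which the tight cyclic transition state of the secondary enamine provides. The C7 centre is not involved and survives unchanged.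

Step 3
Reactants: 7 (+)-α-cyperone
Product: 8 7β-isopropenyl-4,4,10β-trimethyl-5α-decalin-3-one
Conditions: Li, NH3(l)/THF, t-BuOH (1 equiv), −78 °C; then MeI, −78 to −33 °C; NH4Cl
Reagents that add atoms: methyl iodide, CI
Why: Dissolving-metal reductive alkylation of the enone protonates C5 axially from the α face to give the trans-fused lithium enolate, which is methylated regiospecifically at C4 to the gem-dimethyl ketone, the isolated isopropenyl alkene being inert to Li/NH3.

Step 4
Reactants: 8 7β-isopropenyl ketone
Product: 10 7β-acetoxy-4,4,10β-trimethyl-5α-decalin-3-one, via methoxy hydroperoxide 9 (not isolated)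
Conditions: O3, CH2Cl2/MeOH, −78 °C; then Ac2O, Et3N, DMAP (cat.), 0 °C to rt
Reagents that add atoms: ozone, [O-][O+]=O; methanol, CO
Why: Ozonolysis in methanol turns the isopropenyl group into the α-methoxy hydroperoxide 9, whose O-acetylation triggers a Criegee rearrangement in which C7 migrates to oxygen with retention (the acetyl carbons are those of the old isopropenyl group and acetate removes the O-methyl as methyl acetate), so the equatorial 7β-acetate should form while the C3 ketone, which a peracid Baeyer–Villiger oxidation would attack, is left alone.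

Step 5
Reactants: 10 7β-acetoxy ketone
Product: 11 7β-acetoxy-3,3-ethylenedioxy-4,4,10β-trimethyl-5α-decalin
Conditions: HOCH2CH2OH, TsOH·H2O (cat.), toluene, reflux, Dean–Stark
Reagents that add atoms: ethylene glycol, OCCO
Why: Acid-catalysed ketalisation with azeotropic water removal masks the only ketone as its dioxolane, the acetate being stable to these conditions.

Step 6
Reactants: 11 ketal acetate
Product: 12 3,3-ethylenedioxy-4,4,10β-trimethyl-5α-decalin-7β-ol
Conditions: K2CO3, MeOH, rt
Reagents that add atoms: none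
Why: Base-catalysed transesterification (methanolysis) frees the 7β-alcohol without touching the ketal.

Step 7
Reactants: 12 ketal alcohol
Product: 13 3,3-ethylenedioxy-4,4,10β-trimethyl-5α-decalin-7-one
Conditions: Pr4N[RuO4] (cat.), NMO, 4 Å MS, CH2Cl2, rt
Reagents that add atoms: none
Why: Ley–Griffith oxidation under neutral conditions converts the secondary alcohol into the ketone and leaves the acid-sensitive dioxolane intact.

Step 8
Reactants: 13 ketal 7-ketone
Product: 15 3,3-ethylenedioxy-4,4,10β-trimethyl-5α-Δ8(9)-octalin-7-one, via silyl enol ether 14 (not isolated)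
Conditions: LiN(i-Pr)2, THF, −78 °C; TMSCl; then Pd(OAc)2, MeCN, rt
Reagents that add atoms: none
Why: Kinetic deprotonation should occur at C8, because C6 is shielded by C5 and the C4 methyls and enolisation away from the ring fusion is favoured as in trans-2-decalones, and Saegusa–Ito oxidation of the trapped silyl enol ether 14 by Pd(OAc)2 then gives the C8–C9 enone.

Step 9
Reactants: 15 Δ8(9)-enone
Product: 17 9-allyl-3,3-ethylenedioxy-4,4,10β-trimethyl-5α-Δ8(9)-octalin-7-one, via silyl enol ether 16 (not isolated)
Conditions: CH2=CHCH2MgBr, CuBr·SMe2, TMSCl, THF, −78 °C; then Pd(OAc)2, MeCN, rt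
Reagents that add atoms: allylmagnesium bromide, C=CC[Mg]Br
Why: TMSCl-accelerated conjugate addition of allylcopper forms the C9–C11 bond on the α face anti to the C10 methyl and delivers silyl enol ether 16 directly, and its Saegusa–Ito oxidation erases that misplaced C9 centre and returns the enone with the allyl group on C9.

Step 10
Reactants: 17 9-allyl enone
Product: 18 9β-allyl-8α-(hydroxymethyl)-3,3-ethylenedioxy-4,4,10β-trimethyl-5α-decalin-7-one
Conditions: Li, NH3(l)/THF, t-BuOH (1 equiv), −78 °C; evaporate NH3; CH2O (g), THF, −78 °C; NH4Cl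
Reagents that add atoms: formaldehyde, C=O
Why: Dissolving-metal reduction of the β,β-disubstituted enone protonates C9 axially from the α face so that the allyl chain becomes equatorial (9β, the more stable arrangement), and the regiodefined lithium enolate is then trapped at C8 by monomeric formaldehyde in an aldol-type hydroxymethylation.

Step 11
Reactants: 18 hydroxymethyl ketone
Product: 20 9β-allyl-8-methylene-3,3-ethylenedioxy-4,4,10β-trimethyl-5α-decalin-7-one, via mesylate 19 (not isolated)
Conditions: MsCl, Et3N, CH2Cl2, 0 °C; then DBU, rt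
Reagents that add atoms: none
Why: Mesylation of the primary alcohol and E1cB elimination of the β-mesyloxy ketone 19 give the exocyclic α-methylene ketone, which has no acidic hydrogen that would let base move the double bond into the ring.

Step 12
Reactants: 20 exocyclic enone
Product: 23 9β-(2-hydroxyethyl)-8-methylene-3,3-ethylenedioxy-4,4,10β-trimethyl-5α-decalin-7β-ol, via keto aldehyde 21 (not isolated), via hydroxy enone 22 (not isolated)
Conditions: O3, pyridine, CH2Cl2, −78 °C; then NaBH4, MeOH, −78 °C; then CeCl3·7H2O, NaBH4, −78 to −20 °C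
Reagents that add atoms: ozone, [O-][O+]=O
Why: Ozone should cleave the electron-rich monosubstituted alkene much faster than the electron-poor conjugated methylene group (pyridine-mediated ozonolysis gives aldehyde 21 directly), borohydride at −78 °C reduces the aldehyde before the enone, and the Luche reduction then delivers hydride 1,2 and axially from the α face of C7 to give the equatorial 7β-alcohol.

Step 13
Reactants: 23 ketal diol
Product: 24 7β-hydroxy-9β-(2-hydroxyethyl)-8-methylene-4,4,10β-trimethyl-5α-decalin-3-one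
Conditions: PPTS, acetone/H2O, 50 °C
Reagents that add atoms: water, O
Why: Mild acid-catalysed ketal hydrolysis removes the strained dioxolane of the hindered C3 ketone under conditions too weak to ionise the allylic alcohol.

Step 14
Reactants: 24 keto diol
Product: 25 7,12-bis-O-TBS ether of 24
Conditions: TBSCl, imidazole, DMAP (cat.), DMF, 40 °C
Reagents that add atoms: tert-butyldimethylsilyl chloride, CC(C)(C)[Si](C)(C)Cl
Why: Silyl ether formation with TBSCl and imidazole protects the primary and the equatorial allylic hydroxyl groups, the ketone being inert.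

Step 15
Reactants: 25 bis-TBS ketone
Product: 27 2α-chloro-7,12-bis-O-TBS ketone, via silyl enol ether 26 (not isolated)
Conditions: LiN(i-Pr)2, TMSCl, THF, −78 °C; then NCS, THF, 0 °C
Reagents that add atoms: N-chlorosuccinimide, O=C1CCC(=O)N1Cl
Why: C2 is the only enolisable position of the C3 ketone because C4 is quaternary, so silyl enol ether 26 forms regiospecifically and its electrophilic α-chlorination should occur on the α face, away from the axial C4β and C10 methyls, to give the equatorial 2α-chloride, which is also the thermodynamically preferred epimer.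

Step 16
Reactants: 27 2α-chloro ketone
Product: 28 2α-chloro-3β-hydroxy-7,12-bis-O-TBS compound
Conditions: NaBH4, MeOH/CH2Cl2, −20 °C
Reagents that add atoms: none
Why: Borohydride reduction delivers hydride axially from the α face, the β face being blocked by the axial C4 methyl, to give the equatorial 3β-alcohol, and the trans-diequatorial chlorohydrin so formed cannot close to an epoxide at this temperature.

Step 17
Reactants: 28 chlorohydrin
Product: 29 2α-chloro-3β,7β,12-tris-O-TBS compound
Conditions: TBSOTf, 2,6-lutidine, CH2Cl2, 0 °C to rt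
Reagents that add atoms: tert-butyldimethylsilyl triflate, CC(C)(C)[Si](C)(C)OS(=O)(=O)C(F)(F)F
Why: Silyl ether formation with the powerful silylating agent TBSOTf should cap the hindered neopentyl-type 3β-hydroxyl that TBSCl would leave free.

Step 18
Reactants: 29 tris-TBS ether
Product: 30 2α-chloro-3β,7β-bis-O-TBS-12-ol
Conditions: HF·pyridine, pyridine, THF, 0 °C
Reagents that add atoms: none
Why: Selective desilylation with buffered HF·pyridine cleaves the unhindered primary TBS ether much faster than the two secondary ones.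

Step 19
Reactants: 30 primary alcohol
Product: 31 2α-chloro-3β,7β-bis-O-TBS-12-al (C9β-CH2CHO)
Conditions: Dess–Martin periodinane, NaHCO3, CH2Cl2, rt
Reagents that add atoms: none
Why: Dess–Martin oxidation under bicarbonate buffer converts the primary alcohol into the aldehyde without over-oxidation or loss of silyl groups.

Step 20
Reactants: 32 (R)-4-benzyl-2-oxazolidinone; 33 succinic anhydride
Product: 34 4-[(R)-4-benzyl-2-oxooxazolidin-3-yl]-4-oxobutanoic acid
Conditions: n-BuLi, THF, −78 °C; then 33, −78 to 0 °C; aq HCl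
Reagents that add atoms: none
Why: N-Acylation of the lithiated oxazolidinone by ring opening of the cyclic anhydride gives the imide acid in one operation.

Step 21
Reactants: 34 imide acid
Product: 36 4-[(R)-4-benzyl-2-oxooxazolidin-3-yl]-4-oxobutanamide, via mixed anhydride 35 (not isolated)
Conditions: i-BuOCOCl, N-methylmorpholine, THF, −15 °C; then NH3 (dioxane), −15 to 0 °C
Reagents that add atoms: ammonia, N
Why: Mixed-anhydride amidation should be selective because the carbonic anhydride 35 is far more electrophilic towards ammonia at low temperature than the imide carbonyl.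

Step 22
Reactants: 31 aldehyde; 36 imide amide
Product: 37 (12S,13R)-syn-aldol adduct
Conditions: 36, Bu2BOTf, i-Pr2NEt, CH2Cl2, −78 to 0 °C; then 31, −78 to 0 °C; H2O2, pH 7 buffer, MeOH
Reagents that add atoms: none
Why: In this Evans syn-aldol reaction the Z-boron enolate of the imide adds to the aldehyde through a closed chair transition state on the enolate face opposite the benzyl group, so the (R)-auxiliary should set 12S and 13R, extra Bu2BOTf and base being used to cover the carboxamide.

Step 23
Reactants: 37 aldol adduct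
Product: 38 3,7-bis-O-TBS-3β-hydroxylissoclimide
Conditions: DBU, THF, 0 °C to rt
Reagents that add atoms: none
Why: Base-promoted intramolecular N-acylation of the primary amide by the activated N-acyloxazolidinone (5-exo-trig) closes the succinimide and expels the auxiliary, and deprotonation of the new imide N–H then guards C13 against epimerisation and the aldol against retro-cleavage.

Step 24
Reactants: 38 bis-TBS imide
Product: 39 3β-hydroxylissoclimide
Conditions: HF·pyridine, THF, 0 °C to rt
Reagents that add atoms: none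
Why: Acidic fluoride desilylation removes both silyl ethers under conditions that leave the β-hydroxy imide, the chloride and the allylic alcohol untouched.

Compound list
1 | (+)-dihydrocarvone, (2R,5R)-2-methyl-5-(prop-1-en-2-yl)cyclohexan-1-one | C1[C@@H](C(C)=C)CC(=O)[C@H](C)C1 | starting material
2 | (R)-1-phenylethylamine | C[C@H](c1ccccc1)N | starting material
3 | (E)-N-[(R)-1-phenylethyl]imine of dihydrocarvone | C1[C@@H](C(C)=C)C/C(=N\[C@H](C)c2ccccc2)[C@H](C)C1 | intermediate
4 | ethyl vinyl ketone (pent-1-en-3-one) | C=CC(=O)CC | starting material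
5 | Michael adduct imine: N-[(R)-1-phenylethyl]imine of (2S,5R)-2-methyl-2-(3-oxopentyl)-5-(prop-1-en-2-yl)cyclohexanone | C1[C@@H](C(C)=C)C/C(=N\[C@H](C)c2ccccc2)[C@](C)(CCC(=O)CC)C1 | intermediate
6 | (2S,5R)-2-methyl-2-(3-oxopentyl)-5-(prop-1-en-2-yl)cyclohexan-1-one | C1[C@@H](C(C)=C)CC(=O)[C@](C)(CCC(=O)CC)C1 | intermediate
7 | (+)-α-cyperone, (4aS,7R)-1,4a-dimethyl-7-(prop-1-en-2-yl)-4,4a,5,6,7,8-hexahydronaphthalen-2(3H)-one | C1[C@@H](C(C)=C)CC2=C(C)C(=O)CC[C@]2(C)C1 | intermediate
8 | 7β-isopropenyl-4,4,10β-trimethyl-5α-decalin-3-one (trans-fused) | C1[C@@H](C(C)=C)C[C@H]2C(C)(C)C(=O)CC[C@]2(C)C1 | intermediate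
9 | 7β-(1-hydroperoxy-1-methoxyethyl)-4,4,10β-trimethyl-5α-decalin-3-one (epimers at the peroxy carbon) | C1[C@@H](C(C)(OC)OO)C[C@H]2C(C)(C)C(=O)CC[C@]2(C)C1 | intermediate
10 | 7β-acetoxy-4,4,10β-trimethyl-5α-decalin-3-one | C1[C@@H](OC(C)=O)C[C@H]2C(C)(C)C(=O)CC[C@]2(C)C1 | intermediate
11 | 7β-acetoxy-3,3-ethylenedioxy-4,4,10β-trimethyl-5α-decalin | C1[C@@H](OC(C)=O)C[C@H]2C(C)(C)C3(OCCO3)CC[C@]2(C)C1 | intermediate
12 | 3,3-ethylenedioxy-4,4,10β-trimethyl-5α-decalin-7β-ol | C1[C@@H](O)C[C@H]2C(C)(C)C3(OCCO3)CC[C@]2(C)C1 | intermediate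
13 | 3,3-ethylenedioxy-4,4,10β-trimethyl-5α-decalin-7-one | C1C(=O)C[C@H]2C(C)(C)C3(OCCO3)CC[C@]2(C)C1 | intermediate
14 | Δ7(8) trimethylsilyl enol ether of 13 | C1=C(O[Si](C)(C)C)C[C@H]2C(C)(C)C3(OCCO3)CC[C@]2(C)C1 | intermediate
15 | 3,3-ethylenedioxy-4,4,10β-trimethyl-5α-Δ8(9)-octalin-7-one | C=1C(=O)C[C@H]2C(C)(C)C3(OCCO3)CC[C@]2(C)C=1 | intermediate
16 | 9α-allyl-Δ7(8) trimethylsilyl enol ether (9β-H) | C1=C(O[Si](C)(C)C)C[C@H]2C(C)(C)C3(OCCO3)CC[C@]2(C)[C@@H]1CC=C | intermediate
17 | 9-allyl-3,3-ethylenedioxy-4,4,10β-trimethyl-5α-Δ8(9)-octalin-7-one | C=1C(=O)C[C@H]2C(C)(C)C3(OCCO3)CC[C@]2(C)C=1CC=C | intermediate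
18 | 9β-allyl-8α-(hydroxymethyl)-3,3-ethylenedioxy-4,4,10β-trimethyl-5α-decalin-7-one (9α-H) | OC[C@@H]1C(=O)C[C@H]2C(C)(C)C3(OCCO3)CC[C@]2(C)[C@H]1CC=C | intermediate
19 | methanesulfonate of the primary alcohol of 18 | CS(=O)(=O)OC[C@@H]1C(=O)C[C@H]2C(C)(C)C3(OCCO3)CC[C@]2(C)[C@H]1CC=C | intermediate
20 | 9β-allyl-8-methylene-3,3-ethylenedioxy-4,4,10β-trimethyl-5α-decalin-7-one | C=C1C(=O)C[C@H]2C(C)(C)C3(OCCO3)CC[C@]2(C)[C@H]1CC=C | intermediate
21 | 9β-(2-oxoethyl)-8-methylene-3,3-ethylenedioxy-4,4,10β-trimethyl-5α-decalin-7-one | C=C1C(=O)C[C@H]2C(C)(C)C3(OCCO3)CC[C@]2(C)[C@H]1CC=O | intermediate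
22 | 9β-(2-hydroxyethyl)-8-methylene-3,3-ethylenedioxy-4,4,10β-trimethyl-5α-decalin-7-one | C=C1C(=O)C[C@H]2C(C)(C)C3(OCCO3)CC[C@]2(C)[C@H]1CCO | intermediate
23 | 9β-(2-hydroxyethyl)-8-methylene-3,3-ethylenedioxy-4,4,10β-trimethyl-5α-decalin-7β-ol | C=C1[C@@H](O)C[C@H]2C(C)(C)C3(OCCO3)CC[C@]2(C)[C@H]1CCO | intermediate
24 | 7β-hydroxy-9β-(2-hydroxyethyl)-8-methylene-4,4,10β-trimethyl-5α-decalin-3-one | C=C1[C@@H](O)C[C@H]2C(C)(C)C(=O)CC[C@]2(C)[C@H]1CCO | intermediate
25 | 7,12-bis-O-TBS ether of 24 | C=C1[C@@H](O[Si](C)(C)C(C)(C)C)C[C@H]2C(C)(C)C(=O)CC[C@]2(C)[C@H]1CCO[Si](C)(C)C(C)(C)C | intermediate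
26 | Δ2 trimethylsilyl enol ether of 25 | C=C1[C@@H](O[Si](C)(C)C(C)(C)C)C[C@H]2C(C)(C)C(O[Si](C)(C)C)=CC[C@]2(C)[C@H]1CCO[Si](C)(C)C(C)(C)C | intermediate
27 | 2α-chloro derivative of 25 | C=C1[C@@H](O[Si](C)(C)C(C)(C)C)C[C@H]2C(C)(C)C(=O)[C@H](Cl)C[C@]2(C)[C@H]1CCO[Si](C)(C)C(C)(C)C | intermediate
28 | 2α-chloro-3β-ol with 7β- and 12-OTBS | C=C1[C@@H](O[Si](C)(C)C(C)(C)C)C[C@H]2C(C)(C)[C@@H](O)[C@H](Cl)C[C@]2(C)[C@H]1CCO[Si](C)(C)C(C)(C)C | intermediate
29 | 2α-chloro-3β,7β,12-tris-O-TBS compound | C=C1[C@@H](O[Si](C)(C)C(C)(C)C)C[C@H]2C(C)(C)[C@@H](O[Si](C)(C)C(C)(C)C)[C@H](Cl)C[C@]2(C)[C@H]1CCO[Si](C)(C)C(C)(C)C | intermediate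
30 | 2α-chloro-3β,7β-bis-O-TBS-12-ol | C=C1[C@@H](O[Si](C)(C)C(C)(C)C)C[C@H]2C(C)(C)[C@@H](O[Si](C)(C)C(C)(C)C)[C@H](Cl)C[C@]2(C)[C@H]1CCO | intermediate
31 | 2α-chloro-3β,7β-bis-O-TBS-12-al | C=C1[C@@H](O[Si](C)(C)C(C)(C)C)C[C@H]2C(C)(C)[C@@H](O[Si](C)(C)C(C)(C)C)[C@H](Cl)C[C@]2(C)[C@H]1CC=O | intermediate
32 | (R)-4-benzyl-2-oxazolidinone | O=C1N[C@H](Cc2ccccc2)CO1 | starting material
33 | succinic anhydride | O=C1CCC(=O)O1 | starting material
34 | 4-[(R)-4-benzyl-2-oxooxazolidin-3-yl]-4-oxobutanoic acid | OC(=O)CCC(=O)N1[C@H](Cc2ccccc2)COC1=O | intermediate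
35 | isobutyl carbonic mixed anhydride of 34 | CC(C)COC(=O)OC(=O)CCC(=O)N1[C@H](Cc2ccccc2)COC1=O | intermediate
36 | 4-[(R)-4-benzyl-2-oxooxazolidin-3-yl]-4-oxobutanamide | NC(=O)CCC(=O)N1[C@H](Cc2ccccc2)COC1=O | intermediate
37 | (12S,13R)-syn-aldol adduct, C16 acyl oxazolidinone and C15 carboxamide | C=C1[C@@H](O[Si](C)(C)C(C)(C)C)C[C@H]2C(C)(C)[C@@H](O[Si](C)(C)C(C)(C)C)[C@H](Cl)C[C@]2(C)[C@H]1C[C@H](O)[C@@H](CC(N)=O)C(=O)N1[C@H](Cc2ccccc2)COC1=O | intermediate
38 | 3,7-bis-O-TBS-3β-hydroxylissoclimide | C=C1[C@@H](O[Si](C)(C)C(C)(C)C)C[C@H]2C(C)(C)[C@@H](O[Si](C)(C)C(C)(C)C)[C@H](Cl)C[C@]2(C)[C@H]1C[C@H](O)[C@H]1CC(=O)NC1=O | intermediate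
39 | 3β-hydroxylissoclimide | C=C1[C@@H](O)C[C@H]2C(C)(C)[C@@H](O)[C@H](Cl)C[C@]2(C)[C@H]1C[C@H](O)[C@H]1CC(=O)NC1=O | target

Total step count: 24. Longest linear sequence: 22 steps (steps 1–19 and 22–24); steps 20–21 prepare the aldol partner.

Steps most likely to fail

Step 2. Facial selectivity at C10 may erode, since auxiliary control has to outweigh the ring's preference for axial attack cis to the isopropenyl group; conjugate addition of the hindered enamine may also be slow enough for the enone to polymerise. The fallback replaces auxiliary control by substrate control and sets out from 1. Markovnikov addition of HBr in AcOH to the isopropenyl group should give the tertiary bromide 8-bromo-p-menthan-2-one F1. KOH in MeOH then closes the cyclopropane by intramolecular enolate alkylation to 2-carone F2. The fused dimethylcyclopropane blocks its own face and the bridgehead α-position, so base-mediated Robinson annulation with 4 (KOH, EtOH) alkylates the methyl-bearing carbon anti to the three-membered ring to give the cyclopropyl diketone F3 and, after aldol condensation, the cyclopropane-fused enone F4. HCl opens the vinylogous cyclopropyl ketone by homoconjugate addition to the tertiary chloride 11-chloroeudesm-4-en-3-one F5, and dehydrochlorination with NaOAc in hot AcOH returns to the route at 7.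

Step 10. The ketone may be over-reduced, proton transfer may quench or scramble the enolate before formaldehyde is captured, formaldehyde may oligomerise, or C9 may be protonated from the wrong face. The fallback delivers hydride instead of an electron and sets out from 17. Conjugate hydrosilylation with [(Ph3P)CuH]6 (cat.) and PhMe2SiH adds hydride to C9 from the α face, as other nucleophiles do, and should give the dimethylphenylsilyl enol ether F6. Mannich reaction with Me2N=CH2+ I− gives the 8-(dimethylaminomethyl) ketone F7. Quaternisation with MeI to the trimethylammonium iodide F8 and elimination with NaHCO3 returns to the route at 20.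

Step 22. The primary carboxamide may sequester the boron triflate, leaving enolisation incomplete and diastereocontrol poor. The fallback carries the amide as a nitrile and sets out from 32 and 31. 3-Cyanopropanoic acid is activated with pivaloyl chloride and Et3N as the mixed anhydride F9 and acylates 32 (LiCl, THF) to the cyano imide (R)-4-benzyl-3-(3-cyanopropanoyl)oxazolidin-2-one F10. The same boron aldol with 31 should give the cyano syn-aldol adduct F11. Neutral hydration of the nitrile with [PtH(PMe2OH)(PMe2O)2H] (cat.) in EtOH/H2O at 80 °C returns to the route at 37.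

Further compounds
F1 | step 2 | 8-bromo-p-menthan-2-one (hydrobromide of 1) | C1[C@@H](C(C)(C)Br)CC(=O)[C@H](C)C1
F2 | step 2 | 2-carone, 3,7,7-trimethylbicyclo[4.1.0]heptan-2-one (C3 epimerisable) | C1[C@H]2C(C)(C)[C@H]2C(=O)[C@H](C)C1
F3 | step 2 | 3-methyl-3-(3-oxopentyl)-7,7-dimethylbicyclo[4.1.0]heptan-2-one, chain anti to the cyclopropane | C1[C@H]2C(C)(C)[C@H]2C(=O)[C@](C)(CCC(=O)CC)C1
F4 | step 2 | 6,7-(dimethylmethano)-bridged eudesm-4-en-3-one (cyclopropane-fused enone) | C1[C@H]3C(C)(C)[C@H]3C2=C(C)C(=O)CC[C@]2(C)C1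
F5 | step 2 | 11-chloroeudesm-4-en-3-one (hydrochloride of 7) | C1[C@@H](C(C)(C)Cl)CC2=C(C)C(=O)CC[C@]2(C)C1
F6 | step 10 | 9β-allyl-Δ7(8) dimethylphenylsilyl enol ether (9α-H) | C1=C(O[Si](C)(C)c4ccccc4)C[C@H]2C(C)(C)C3(OCCO3)CC[C@]2(C)[C@H]1CC=C
F7 | step 10 | 9β-allyl-8α-(dimethylaminomethyl)-3,3-ethylenedioxy-4,4,10β-trimethyl-5α-decalin-7-one | CN(C)C[C@@H]1C(=O)C[C@H]2C(C)(C)C3(OCCO3)CC[C@]2(C)[C@H]1CC=C
F8 | step 10 | trimethylammonium iodide of F7 | C[N+](C)(C)C[C@@H]1C(=O)C[C@H]2C(C)(C)C3(OCCO3)CC[C@]2(C)[C@H]1CC=C.[I-]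
F9 | step 22 | 3-cyanopropanoic pivalic anhydride | N#CCCC(=O)OC(=O)C(C)(C)C
F10 | step 22 | (R)-4-benzyl-3-(3-cyanopropanoyl)oxazolidin-2-one | N#CCCC(=O)N1[C@H](Cc2ccccc2)COC1=O
F11 | step 22 | (12S,13R)-syn-aldol adduct with C15 nitrile | C=C1[C@@H](O[Si](C)(C)C(C)(C)C)C[C@H]2C(C)(C)[C@@H](O[Si](C)(C)C(C)(C)C)[C@H](Cl)C[C@]2(C)[C@H]1C[C@H](O)[C@@H](CC#N)C(=O)N1[C@H](Cc2ccccc2)COC1=O
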